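The easy step in a chain length is counting the chains. I took each initiator molecule to give two radicals, and two that join make one chain, so I assumed one chain per initiator molecule charged; the earlier runs do not show chains.

all flasks: free monomer 0.044 M
- dusk: protic impurity 2.2 mM; initiator 0.097 mM; run made earlier
- midnight: protic impurity 2.2 mM; initiator 0.34 mM; run made earlier
- north-west: protic impurity 2.20 mM; initiator 0.22 mM; time 50 h
- east: protic impurity 2.20 mM; initiator 0.080 mM; time 50 h

| run | time / h | monomer in chains / % | free monomer / % |
|---|---|---|---|
| dusk | 2.00 | 39 | 55 |
| dusk | 6.00 | 61 | 35 |
| dusk | 12.0 | 64 | 33 |
| dusk | 20.0 | 65 | 32 |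
| dusk | 25.0 | 65 | 31 |
| midnight | 5.00 | 78 | 18 |
| midnight | 10.0 | 82 | 12 |
| midnight | 15.0 | 81 | 13 |
| midnight | 20.0 | 83 | 13 |
| midnight | 25.0 | 81 | 11 |

(readings scatter by 1.5 percentage points)

- the average divides the monomer in chains by the number of chains, living and dead together; two radicals that join make one chain
- the earlier runs do not show the number of chains; that part of a forecast is a guess

- which of the two ends with the longer chains by the average number of monomer units in a chain (living and dead chains, two that joined counted as one) ("neither" if they lie within 10%) (north-west / east / neither)
- average number of monomer units in a chain (living and dead chains, two that joined counted as one) at the end, north-west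
- average number of monomer units in a chain (living and dead chains, two that joined counted as one) at the end, east

Both runs stall with free monomer left, as in a dead-end polymerization. I let each protic impurity take one monomer, which leaves a usable share of 95.0%; the midnight columns sum to 94.0% at 10.0 h. Dusk stalled near 32% free, a stall exponent x = ln(usable share / free share) of 1.09. I let x grow with the square root of the initiator charge, which gives 2.04 for midnight, where the reading gives 2.07. In east L, the monomer in chains per initiator molecule charged, came to 328. In north-west it came to 153, so I expected east to be longer.

The forecast named east, with 255 for north-west and 550 for east, on the words "Assuming efficiency about 0.6 and combination"; my lengths are shorter than its, 153 and 328.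

The flask gave east: 155 in north-west and 334 in east.

    initiator → 2 initiating radical (k = 0.0110 min⁻¹)
    free monomer + initiating radical → growing radical + monomer in chains (k = 8.36 × 10⁵ L mol⁻¹ s⁻¹)
    free monomer + growing radical → monomer in chains + growing radical, rate k3*[growing radical]*[free monomer] (k = 10900 L mol⁻¹ s⁻¹)
    2 growing radical → dead chain (k = 2.00 × 10⁸ L mol⁻¹ s⁻¹)
    protic impurity + free monomer → quenched substrate (k = 32.9 L mol⁻¹ min⁻¹)
    free monomer → decomposition product (k = 2.36 × 10⁻⁵ min⁻¹)

At 50.0 h east held 8.00 × 10⁻⁵ M of dead chains from 0.080 mM of initiator, one chain per initiator molecule. A neighbouring flask is east with 0.0088 M of protic impurity, 0.200 equiv to the free monomer. Keeping x and the count, I lowered the usable share to 80.0%, which takes L from 328 to 276. That flask ended with 8.00 × 10⁻⁵ M of dead chains, 51.2% of monomer in chains and an average length of 281.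

The earlier runs and the new flask are simulated from invented constants.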